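## The problem

Target 13 is a cyclobutane in which every ring carbon is a methine stereocentre: C1 and C3 carry 3,4-dimethoxyphenyl groups, and C2 and C4 carry carbonyl groups bound as imides to the nitrogen atoms of two 5,6-dihydropyridin-2(1H)-one rings. The substituents sit head to tail, the aryl groups trans to each other and the acyl groups trans to each other, so each acyl group is cis to one aryl neighbour and trans to the other. With two identical pairs this arrangement has a centre of inversion, so 13 is achiral and only relative configuration has to be controlled. C2 and C4 are enolisable and could be corrected afterwards; C1 and C3 are not, so the trans relation of the aryl groups must be set kinetically. If the last two ring hydrogens are added cis to a cyclobutene, they must enter on the face that already carries the substituents of the two sp3 carbons, against the steric bias, so a ring substituent has to direct the reagent. The N-acyl dihydropyridinone units are acyl donors, Michael acceptors and reducible alkenes and must be attached last; the strained ring will not tolerate an alkoxide β to a carbonyl group (retro-aldol opening) or long heating at the cyclobutene stage. The feature that invites a pericyclic construction is the C1–C2 bond: C1, C2, C3 and C4 with their substituents are C6, C3, C4 and C5 of a 2-pyrone bearing aryl at C6, aryl at C4, an ester at C5 and, as the future C2 acyl group, its own lactone carbonyl on C3, so that joining pyrone C3 to C6 closes the four-membered ring with all four substituents in place.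

## Retrosynthesis

**Imide bonds.** The two imide N–C(=O) bonds are cut first, giving the centrosymmetric diacid 10 and two molecules of commercial 5,6-dihydropyridin-2(1H)-one 11. This removes the only groups of 13 that are incompatible with light, acid, hydrogen and hydroxide. The forward step must acylate a weakly nucleophilic lactam nitrogen twice without enolising C2 or C4; the bis(acid chloride) 12 and two equivalents of the lithium salt of 11 at low temperature are planned.

**Ester and two ring C–H bonds.** Diacid 10 is traced to its mono methyl ester 9, and 9 to the cyclobutene acid 8 by removing the hydrogens from one aryl-bearing and the ester-bearing carbon. In 8 the two remaining stereocentres are cis (carboxyl and aryl). Delivery of H2 from their face creates both new centres correctly at once: the new aryl carbon trans to its carboxyl neighbour and to the other aryl group, and the ester trans to the acid. The neighbouring option, reduction from the open face followed by epimerisation, can only reach cis-diaryl isomers. The cut therefore asks for a carboxyl-directed hydrogenation of a tetrasubstituted alkene on its crowded face. Acid and ester stay differentiated until then so that only the carboxyl group on sp3 carbon directs.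

**Benzylic C–H for lactone C–O.** The benzylic C–H bond at the sp3 aryl carbon of 8 is exchanged for a C–O bond that ties the carboxyl group back as the β-lactone of bicycle 7. Carrying the lactone through alkene saturation and ester equilibration was weighed and set aside. An ester enolate next to the lactone oxygen would eliminate to 8 in any case, and replacing an acyloxy group by hydrogen with retention at a quaternary benzylic carbon is not a dependable outcome of hydrogenolysis. Opening first uses the most labile bond of 7 (tertiary, benzylic, allylic, in a four-membered lactone): ionisation gives a 1,3-diaryl cyclobutenyl cation, and hydride capture at either end, anti to the carboxyl group, gives the same cis acid 8 as a racemate.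

**Key cut.** Cutting the bond between the two bridgehead carbons of 7 (C1–C2 of 13, C6–C3 of the pyrone) opens the bicycle to the planar, stereocentre-free 2-pyrone 6. Against an intermolecular head-to-tail union of two cinnamate-type alkenes in solution, this cut needs no regio- or facial control between two partners. One intramolecular bond forms and the cis ring fusion is dictated by geometry. The forward reaction is a singlet 4π photocyclisation that must outrun ketene formation and dimerisation and whose product must be kept cold.

**Pyrone ring.** Pyrone 6 is cut at C4–C5 and at the ring O–C2 bond into the aryl propiolate 3 and the commercial β-keto ester 4. The whole substitution pattern of the cyclobutane then comes from one condensation in a flat ring at no stereochemical cost. The forward reaction is a Michael addition followed by lactonisation.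

**Aryl–alkyne bond.** Propiolate 3 is cut at the aryl–alkyne bond into 4-iodoveratrole 1 and methyl propiolate 2, to be joined by Sonogashira coupling.

## Roads not taken

**Alternative 1:** Both arenes are disconnected. Each would be grown from an ethynyl group of dimethyl 2,4-diethynylcyclobutane-1,3-dicarboxylate A2 and a molecule of 2,3-dimethoxybuta-1,3-diene A3. A2 would be derived from cyclobutane-1,2,3,4-tetracarboxylic dianhydride A1, whose cis,trans,cis framework already holds the four ring centres in the required relation.
- Key step: under CoBr2(Ph2PCH2CH2PPh2), zinc and ZnI2, A2 and two molecules of A3 combine in two [4+2] cycloadditions (four C–C bonds) to the bis(cyclohexadiene) A4. Dehydrogenation and hydrolysis then lead to 10.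
- Merit: the ring stereochemistry is bought rather than made, and no step works against a steric bias. In this respect it is better than the chosen plan.
- Weak points: A1 must be opened twice with the head-to-tail sense, where head-to-head half-esters compete. Two carboxyl groups must become alkynes by way of aldehydes on enolisable ring carbons under basic homologation conditions, which puts the purchased configuration at risk. The dialkoxy diene and the enol-ether-containing A4 are acid-sensitive. The sequence is markedly longer.
- Comparison: the chosen plan sets against the secure stereochemistry a route of about half the length and a substitution pattern that needs no regiochemical differentiation.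

**Alternative 2:** The two aryl–ring bonds are cut. trans-N1,N3-Di(quinolin-8-yl)cyclobutane-1,3-dicarboxamide A5 would be arylated twice with 1 under Pd(OAc)2 and AgOAc at its two methylene groups to give A6.
- Merits: amide-directed C–H arylation cis to the directing group is established on cyclobutanes, the arene enters as commercial 1, and the cis aryl/acyl relation is enforced by a palladacycle. That is firmer ground than the directed hydrogenation of step 5 and the photochemistry of step 3, at comparable length.
- Weak points: each methylene of A5 is flanked by both amides, and A6 forms only if the two arylations are steered by different amide groups. If the same amide acts twice the cis-diaryl isomer results, and nothing in the structure enforces the choice. Two auxiliaries must be attached and later cleaved from hindered amides next to epimerisable centres.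
- Comparison: the chosen plan carries no auxiliary, and its aryl/acyl pattern is fixed unambiguously before any stereocentre exists.

**Alternative 3:** The ring is cut in a [3+2] sense with a nitrogen atom temporarily inserted between C1 and C4. Methyl N-(3,4-dimethoxybenzylidene)glycinate A7 and methyl (Z)-3,4-dimethoxycinnamate A8 would combine under Cu(CH3CN)4PF6, a bulky bisphosphine and a tertiary amine in an exo cycloaddition to pyrrolidine A9. Oxidative nitrogen deletion would then contract the ring to the dimethyl ester of 10.
- Merits: metal-bound azomethine ylide cycloadditions set 2,5-cis and, from a Z-alkene, 3,4-cis relations through a well-understood transition state. The route could be as short as or shorter than the chosen one, and its C–C bond formation is better precedented than step 3.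
- Weak points: it needs exo where endo is the usual preference, and it depends on the less stable Z-cinnamate, which can isomerise under the basic copper conditions. The contraction passes through a 1,4-biradical flanked by aryl and ester groups, where fragmentation into two alkenes competes with closure to the strained ring and stereoretention depends on fast collapse.
- Comparison: the chosen plan makes the four-membered ring in a ring-preserving electrocyclisation and never has to close it from an open-chain biradical.

Key step: step 3

Remark on the chemistry: 13 is centrosymmetric and therefore achiral, so all chiral intermediates (7, 8, 9) are planned as racemates; their SMILES strings show one enantiomer.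

## Route

Step 1
Reactants: 1 4-iodoveratrole (4-iodo-1,2-dimethoxybenzene); 2 methyl propiolate
Product: 3 methyl 3-(3,4-dimethoxyphenyl)prop-2-ynoate
Conditions: PdCl2(PPh3)2 (2 mol%), CuI (4 mol%), K2CO3, THF, 65 °C
Reagents that add atoms: none
Why: Sonogashira coupling: oxidative addition of the aryl iodide to zerovalent palladium, transmetalation of the copper acetylide and reductive elimination form the aryl–alkyne bond; an inorganic base in place of an amine avoids conjugate addition to the propiolate.

Step 2
Reactants: 3 methyl 3-(3,4-dimethoxyphenyl)prop-2-ynoate; 4 methyl 3-(3,4-dimethoxyphenyl)-3-oxopropanoate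
Product: 6 methyl 4,6-bis(3,4-dimethoxyphenyl)-2-oxo-2H-pyran-5-carboxylate, via Michael adduct 5 (not isolated)
Conditions: NaOMe, MeOH, 23 °C; then AcOH, 65 °C
Reagents that add atoms: none
Why: Michael addition of the β-keto ester enolate to the β-carbon of the ynoate forms the pyrone C4–C5 bond, and the enol oxygen of the aryl ketone then displaces methoxide from the unsaturated ester (6-exo-trig lactonisation) to give the aromatic 2-pyrone; the geometric isomers of 5 interconvert through the dienolate, so all material can reach 6. This is the classical β-keto ester/alkynoate synthesis of 2-pyrone-5-carboxylates.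

Step 3
Reactants: 6 methyl 4,6-bis(3,4-dimethoxyphenyl)-2-oxo-2H-pyran-5-carboxylate
Product: 7 methyl 1,5-bis(3,4-dimethoxyphenyl)-3-oxo-2-oxabicyclo[2.2.0]hex-5-ene-6-carboxylate (cis-fused racemate)
Conditions: hν (365 nm), degassed CH2Cl2 (2 mM, flow), −40 °C; solution kept cold and used directly
Reagents that add atoms: none
Why: Singlet excitation of the pyrone is followed by disrotatory 4π electrocyclisation of the C3=C4–C5=C6 diene unit, which joins C3 to C6 (cyclobutane C2 to C1). This one C–C bond turns the six-membered ring into a bicycle: the cyclobutene (C3, C4, C5, C6) closes by photochemically allowed 4π electrocyclisation, and the β-lactone (O1, C2, C3, C6) is what remains of the pyrone on the other side of the new bond. The closest known reaction type is the photoisomerisation of 2-pyrone and of 5-alkoxycarbonyl-2-pyrones to 2-oxabicyclo[2.2.0]hex-5-en-3-ones; members with aryl groups at C4 and C6 have not been taken through it, which is the main uncertainty. The two new stereocentres are the bridgeheads; their relative configuration is fixed by geometry, since this bicycle can only be cis-fused, and no absolute control is needed because 13 is achiral. The step needs chemoselectivity for closure over reversible acyl–oxygen cleavage to the ketene, over [2+2] photodimerisation and over secondary photolysis of 7 with loss of CO2. The ketene recloses in a non-nucleophilic solvent; high dilution and the tri- and tetrasubstituted ring double bonds of 6 disfavour dimerisation; irradiation at the long-wavelength edge excites the extended pyrone chromophore but not the less conjugated aryl acrylate chromophore of 7. Low temperature is needed because the bridgehead C–O bond of 7 is tertiary, benzylic and allylic and would ionise or revert on warming.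

Step 4
Reactants: 7 methyl 1,5-bis(3,4-dimethoxyphenyl)-3-oxo-2-oxabicyclo[2.2.0]hex-5-ene-6-carboxylate (cold photolysate)
Product: 8 cis-2,4-bis(3,4-dimethoxyphenyl)-3-(methoxycarbonyl)cyclobut-2-ene-1-carboxylic acid (racemate; carboxyl at C1 and aryl at C4 on the same face)
Conditions: Et3SiH, CF3CO2H, CH2Cl2, −78 → −20 °C
Reagents that add atoms: none
Why: Ionic hydrogenation: the strained lactone C–O bond ionises under acid to a 1,3-diaryl cyclobutenyl cation, which triethylsilane reduces at either aryl-bearing terminus (the two modes give the two enantiomers of the same acid). Hydride should enter anti to the carboxyl group on the adjacent sp3 carbon, which places that aryl group cis to the carboxyl group and defines the face used in step 5.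

Step 5
Reactants: 8 cis-2,4-bis(3,4-dimethoxyphenyl)-3-(methoxycarbonyl)cyclobut-2-ene-1-carboxylic acid
Product: 9 (1α,2β,3β,4α)-2,4-bis(3,4-dimethoxyphenyl)-3-(methoxycarbonyl)cyclobutane-1-carboxylic acid (racemate)
Conditions: [Ir(cod)(PCy3)(py)]PF6 (5–10 mol%), H2 (50 bar), CH2Cl2, 25 °C
Reagents that add atoms: none
Why: Carbonyl-directed homogeneous hydrogenation: the carboxyl oxygen and the alkene bind the cationic iridium dihydride on the same face, so both hydrogens are delivered syn to the carboxyl group and its cis aryl neighbour, against the steric bias. This sets the last two stereocentres at once: the new aryl carbon becomes trans to the carboxyl-bearing carbon and to the other aryl group, and the ester ends trans to the acid, which is the centrosymmetric pattern of 13. Strain release should make the tetrasubstituted cyclobutene more reactive than an ordinary tetrasubstituted enoate.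

Step 6
Reactants: 9 (1α,2β,3β,4α)-2,4-bis(3,4-dimethoxyphenyl)-3-(methoxycarbonyl)cyclobutane-1-carboxylic acid
Product: 10 (1α,2α,3β,4β)-2,4-bis(3,4-dimethoxyphenyl)cyclobutane-1,3-dicarboxylic acid
Conditions: LiOH, THF/H2O, 40 °C; then aq. HCl
Reagents that add atoms: lithium hydroxide, [Li+].[OH-]
Why: Saponification of the methyl ester by acyl–oxygen cleavage; the carboxylate α-carbon is not enolisable under these conditions, and the trans-diacyl arrangement is the one that keeps the two carboxylates apart, so no loss of configuration at the ester carbon is expected.

Step 7
Reactants: 10 (1α,2α,3β,4β)-2,4-bis(3,4-dimethoxyphenyl)cyclobutane-1,3-dicarboxylic acid; 11 5,6-dihydropyridin-2(1H)-one (2 equiv, one for each carboxyl group)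
Product: 13 1,1′-{[(1α,2α,3β,4β)-2,4-bis(3,4-dimethoxyphenyl)cyclobutane-1,3-diyl]dicarbonyl}bis(5,6-dihydropyridin-2(1H)-one), via bis(acid chloride) 12 (not isolated)
Conditions: (COCl)2, DMF (cat.), CH2Cl2, 0 → 23 °C; evaporate; then 11 (2.2 equiv), LiN(SiMe3)2 (2.2 equiv), THF, −78 → −20 °C
Reagents that add atoms: 5,6-dihydropyridin-2(1H)-one (the second equivalent of 11), O=C1C=CCCN1
Why: Acid chloride formation followed by N-acylation of the lithium lactamide, the standard way to N-acyl dihydropyridinones; each of the two acid chloride groups of 12 acylates one molecule of lithiated 11, so two equivalents of the lactam are consumed. Low temperature and addition of 12 to a small excess of the lactamide limit ketene formation and enolisation of the product, so the configuration at C2 and C4 should be kept.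

## Compound list

1 | 4-iodoveratrole (4-iodo-1,2-dimethoxybenzene) | COc1ccc(I)cc1OC | starting material
2 | methyl propiolate | C#CC(=O)OC | starting material
3 | methyl 3-(3,4-dimethoxyphenyl)prop-2-ynoate | COC(=O)C#Cc1ccc(OC)c(OC)c1 | intermediate
4 | methyl 3-(3,4-dimethoxyphenyl)-3-oxopropanoate | COC(=O)CC(=O)c1ccc(OC)c(OC)c1 | starting material
5 | dimethyl (E)-2-(3,4-dimethoxybenzoyl)-3-(3,4-dimethoxyphenyl)pent-3-enedioate (Michael adduct) | COC(=O)/C=C(/c1ccc(OC)c(OC)c1)C(C(=O)OC)C(=O)c1ccc(OC)c(OC)c1 | intermediate (not isolated)
6 | methyl 4,6-bis(3,4-dimethoxyphenyl)-2-oxo-2H-pyran-5-carboxylate | COC(=O)c1c(-c2ccc(OC)c(OC)c2)cc(=O)oc1-c1ccc(OC)c(OC)c1 | intermediate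
7 | methyl 1,5-bis(3,4-dimethoxyphenyl)-3-oxo-2-oxabicyclo[2.2.0]hex-5-ene-6-carboxylate, cis-fused, racemic | O=C1O[C@]2(c3ccc(OC)c(OC)c3)C(C(=O)OC)=C(c3ccc(OC)c(OC)c3)[C@H]12 | intermediate
8 | cis-2,4-bis(3,4-dimethoxyphenyl)-3-(methoxycarbonyl)cyclobut-2-ene-1-carboxylic acid, racemic | COc1ccc(C2=C(C(=O)OC)[C@@H](c3ccc(OC)c(OC)c3)[C@H]2C(=O)O)cc1OC | intermediate
9 | (1α,2β,3β,4α)-2,4-bis(3,4-dimethoxyphenyl)-3-(methoxycarbonyl)cyclobutane-1-carboxylic acid, racemic | COc1ccc([C@H]2[C@H](C(=O)O)[C@H](c3ccc(OC)c(OC)c3)[C@H]2C(=O)OC)cc1OC | intermediate
10 | (1α,2α,3β,4β)-2,4-bis(3,4-dimethoxyphenyl)cyclobutane-1,3-dicarboxylic acid (aryl groups trans, carboxyl groups trans) | COc1ccc([C@H]2[C@H](C(=O)O)[C@H](c3ccc(OC)c(OC)c3)[C@H]2C(=O)O)cc1OC | intermediate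
11 | 5,6-dihydropyridin-2(1H)-one | O=C1C=CCCN1 | starting material
12 | (1α,2α,3β,4β)-2,4-bis(3,4-dimethoxyphenyl)cyclobutane-1,3-dicarbonyl dichloride | COc1ccc([C@H]2[C@H](C(=O)Cl)[C@H](c3ccc(OC)c(OC)c3)[C@H]2C(=O)Cl)cc1OC | intermediate (not isolated)
13 | 1,1′-{[(1α,2α,3β,4β)-2,4-bis(3,4-dimethoxyphenyl)cyclobutane-1,3-diyl]dicarbonyl}bis(5,6-dihydropyridin-2(1H)-one) | COc1ccc([C@H]2[C@H](C(=O)N3CCC=CC3=O)[C@H](c3ccc(OC)c(OC)c3)[C@H]2C(=O)N2CCC=CC2=O)cc1OC | target

## Step count and least certain steps

Total: 7 steps. Longest linear sequence: 7 steps (1 → 3 → 6 → 7 → 8 → 9 → 10 → 13).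

**Step 3 (key step).** The excited 4,6-diaryl pyrone may relax through aryl twisting or charge transfer without closing, or be diverted into acyl–oxygen cleavage and dimerisation; thermal reversion of 7 before step 4 would also appear as no conversion. The fallback gives up the pyrone and uses known solid-state chemistry. It sets out from 1: Heck coupling with acrylic acid (Pd(OAc)2, P(o-tolyl)3, Et3N, DMF, 100 °C) should give (E)-3,4-dimethoxycinnamic acid F1. Irradiation of crystalline F1 in a head-to-tail packed form should effect topochemical [2+2] photodimerisation of two molecules of F1, in which two trans alkenes related by a centre of inversion can only give the centrosymmetric dimer. This returns to the route at 10, followed by step 7.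

**Step 5.** The directing effect of the carboxyl group may not overcome steric approach from the open face, which would give the all-cis isomer. The tetrasubstituted enoate may also fail to turn over, or the iridium hydride may move the double bond. The fallback changes the directing element to a hydroxyl group, the strongest director for this catalyst class. It sets out from 8: chemoselective reduction of the acid with BH3·SMe2 (THF, 0 °C) should give methyl cis-2,4-bis(3,4-dimethoxyphenyl)-3-(hydroxymethyl)cyclobut-1-ene-1-carboxylate F2. Hydroxyl-directed hydrogenation with [Ir(cod)(PCy3)(py)]PF6 and H2 in CH2Cl2 should give methyl (1α,2α,3β,4β)-2,4-bis(3,4-dimethoxyphenyl)-3-(hydroxymethyl)cyclobutane-1-carboxylate F3. Buffered oxidation with TEMPO, NaOCl (cat.) and NaClO2 should pass through methyl (1α,2α,3β,4β)-2,4-bis(3,4-dimethoxyphenyl)-3-formylcyclobutane-1-carboxylate F4 and return to the route at 9.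

**Step 4.** Hydride capture by the planar cation may show poor facial selectivity, and the long-lived cation may alkylate an electron-rich arene of a second molecule or decompose. The fallback sets the stereocentre on the rigid bicycle before the lactone is opened. It sets out from 7: hydrogenation over Rh/Al2O3 (H2, CH2Cl2/EtOAc, −20 °C) should add hydrogen cis from the convex face and give methyl 1,5-bis(3,4-dimethoxyphenyl)-3-oxo-2-oxabicyclo[2.2.0]hexane-6-carboxylate F5, with the 5-aryl and 6-ester groups endo. DBU (CH2Cl2, 0 °C) should then open the lactone by E1cB elimination of the carboxylate from the ester enolate and return to the route at 8.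

**Step 7.** The second acylation may stall, the lactamide may react at oxygen, and ketene formation from 12 or enolisation of the product imide by excess base may erode the configuration at C2 and C4. The fallback builds the unsaturated lactam rings after the acyl–nitrogen bonds are in place. It sets out from 10 by way of 12: reaction with two equivalents of but-3-en-1-amine and Et3N (CH2Cl2, 0 °C) should give (1α,2α,3β,4β)-N1,N3-di(but-3-en-1-yl)-2,4-bis(3,4-dimethoxyphenyl)cyclobutane-1,3-dicarboxamide F6. Double N-acylation with acryloyl chloride (LiN(SiMe3)2, THF, −78 °C) should give (1α,2α,3β,4β)-N1,N3-diacryloyl-N1,N3-di(but-3-en-1-yl)-2,4-bis(3,4-dimethoxyphenyl)cyclobutane-1,3-dicarboxamide F7. Double ring-closing metathesis with the second-generation Grubbs catalyst RuCl2(=CHPh)(H2IMes)(PCy3) (CH2Cl2, 40 °C) should then close both dihydropyridinone rings and return to the route at 13.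

## Further compounds

F1 | step 3 | (E)-3,4-dimethoxycinnamic acid | COc1ccc(/C=C/C(=O)O)cc1OC
F2 | step 5 | methyl cis-2,4-bis(3,4-dimethoxyphenyl)-3-(hydroxymethyl)cyclobut-1-ene-1-carboxylate | COc1ccc(C2=C(C(=O)OC)[C@@H](c3ccc(OC)c(OC)c3)[C@H]2CO)cc1OC
F3 | step 5 | methyl (1α,2α,3β,4β)-2,4-bis(3,4-dimethoxyphenyl)-3-(hydroxymethyl)cyclobutane-1-carboxylate | COc1ccc([C@H]2[C@H](CO)[C@H](c3ccc(OC)c(OC)c3)[C@H]2C(=O)OC)cc1OC
F4 | step 5 | methyl (1α,2α,3β,4β)-2,4-bis(3,4-dimethoxyphenyl)-3-formylcyclobutane-1-carboxylate | COc1ccc([C@H]2[C@H](C=O)[C@H](c3ccc(OC)c(OC)c3)[C@H]2C(=O)OC)cc1OC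
F5 | step 4 | methyl 1,5-bis(3,4-dimethoxyphenyl)-3-oxo-2-oxabicyclo[2.2.0]hexane-6-carboxylate, 5-aryl and 6-ester endo | O=C1O[C@]2(c3ccc(OC)c(OC)c3)[C@H](C(=O)OC)[C@H](c3ccc(OC)c(OC)c3)[C@H]12
F6 | step 7 | (1α,2α,3β,4β)-N1,N3-di(but-3-en-1-yl)-2,4-bis(3,4-dimethoxyphenyl)cyclobutane-1,3-dicarboxamide | COc1ccc([C@H]2[C@H](C(=O)NCCC=C)[C@H](c3ccc(OC)c(OC)c3)[C@H]2C(=O)NCCC=C)cc1OC
F7 | step 7 | (1α,2α,3β,4β)-N1,N3-diacryloyl-N1,N3-di(but-3-en-1-yl)-2,4-bis(3,4-dimethoxyphenyl)cyclobutane-1,3-dicarboxamide | COc1ccc([C@H]2[C@H](C(=O)N(CCC=C)C(=O)C=C)[C@H](c3ccc(OC)c(OC)c3)[C@H]2C(=O)N(CCC=C)C(=O)C=C)cc1OC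
A1 | alternative 1 | cyclobutane-1,2,3,4-tetracarboxylic 1,2:3,4-dianhydride, cis,trans,cis | O=C1OC(=O)[C@@H]2[C@H]1[C@H]1C(=O)OC(=O)[C@@H]21
A2 | alternative 1 | dimethyl (1α,2α,3β,4β)-2,4-diethynylcyclobutane-1,3-dicarboxylate | C#C[C@H]1[C@H](C(=O)OC)[C@H](C#C)[C@H]1C(=O)OC
A3 | alternative 1 | 2,3-dimethoxybuta-1,3-diene | C=C(OC)C(OC)=C
A4 | alternative 1 | dimethyl (1α,2α,3β,4β)-2,4-bis(4,5-dimethoxycyclohexa-1,4-dien-1-yl)cyclobutane-1,3-dicarboxylate | C1(=CCC(OC)=C(OC)C1)[C@H]2[C@H](C(=O)OC)[C@H](C3=CCC(OC)=C(OC)C3)[C@H]2C(=O)OC
A5 | alternative 2 | trans-N1,N3-di(quinolin-8-yl)cyclobutane-1,3-dicarboxamide | O=C(Nc1cccc2cccnc12)[C@H]3C[C@H](C(=O)Nc4cccc5cccnc45)C3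
A6 | alternative 2 | (1α,2α,3β,4β)-2,4-bis(3,4-dimethoxyphenyl)-N1,N3-di(quinolin-8-yl)cyclobutane-1,3-dicarboxamide | COc1ccc([C@H]2[C@H](C(=O)Nc3cccc4cccnc34)[C@H](c3ccc(OC)c(OC)c3)[C@H]2C(=O)Nc2cccc3cccnc23)cc1OC
A7 | alternative 3 | methyl (E)-N-(3,4-dimethoxybenzylidene)glycinate | COC(=O)C/N=C/c1ccc(OC)c(OC)c1
A8 | alternative 3 | methyl (Z)-3-(3,4-dimethoxyphenyl)acrylate | COC(=O)/C=C\c1ccc(OC)c(OC)c1
A9 | alternative 3 | dimethyl 3,5-bis(3,4-dimethoxyphenyl)pyrrolidine-2,4-dicarboxylate, 2,5-cis, 3,4-cis, the two pairs anti | COc1ccc([C@H]2[C@H](C(=O)OC)[C@H](c3ccc(OC)c(OC)c3)[C@@H](C(=O)OC)N2)cc1OC
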